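**Retrosynthetic overview**

1. The target is reached by eight-fold O-demethylation, preceded by closure of the seven-membered ring through the bond from the CH(2,4-dioxyphenyl) carbon to the ortho carbon of a 3,5-dioxyphenyl ring (proton-induced Friedel–Crafts reaction of a stilbene, itself made by Wittig reaction of a central-ring aldehyde).
2. Key disconnection: the two bonds from the central benzene ring to C3 of each dihydrofuran ring (the carbon that carries the 3,5-dioxyphenyl group). Both are made in one operation, with the O–C2 bonds already in place, by imine-directed twofold C–H addition across two O-tethered Z enol ethers.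
3. Enabling feature: on the central benzene ring the carbon bearing the CH2 of the seven-membered ring is flanked on both sides by the ring carbons bonded to furan C3, the furan oxygens sit one position further out, and both dihydrofuran rings are (2R,3R). The core therefore has a local twofold axis through that carbon; as a formyl group (imine) it can direct a metal to both C–H bonds that must become aryl–C3 bonds, and the precursor is a flat, achiral bis(enol ether) of 3,5-dihydroxybenzaldehyde.
4. Ring order: both dihydrofuran rings first (C3/C5 set by a chiral imine, C2/C6 then equilibrated to trans), then the seven-membered ring (fifth stereocentre under substrate control).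
5. The enol ether arms come from one deoxybenzoin: ketone α-arylation, Z enol triflate, Pd-catalysed C–O coupling.

Key step: step 5

Assumption: the 1-aminoindane enantiomer is chosen to deliver the (3R,5R) series; the sense of induction is checked in the first cyclisation.

**Route**

Step 1
Reactants: 1 4'-methoxyacetophenone; 2 1-bromo-3,5-dimethoxybenzene
Product: 3 2-(3,5-dimethoxyphenyl)-1-(4-methoxyphenyl)ethan-1-one
Conditions: Pd2(dba)3 (1 mol%), Xantphos (2.5 mol%), NaOtBu (2.2 equiv), 1 (1.2 equiv), THF, 70 °C
Reagents that add atoms: none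
Why: Palladium-catalysed ketone α-arylation (Buchwald–Hartwig type) of a methyl aryl ketone should stop at mono-arylation because the product is held as its hindered enolate.

Step 2
Reactants: 3 2-(3,5-dimethoxyphenyl)-1-(4-methoxyphenyl)ethan-1-one
Product: 5 (Z)-2-(3,5-dimethoxyphenyl)-1-(4-methoxyphenyl)ethenyl trifluoromethanesulfonate, via potassium Z-enolate 4 (not isolated)
Conditions: KN(SiMe3)2, THF, −78 °C; then PhNTf2, −78 → 0 °C
Reagents that add atoms: N-phenylbis(trifluoromethanesulfonimide), O=S(=O)(N(c1ccccc1)S(=O)(=O)C(F)(F)F)C(F)(F)F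
Why: O-sulfonylation of the only possible enolate; the Z enolate (oxygen and dimethoxyphenyl cis, the two aryl groups trans) is favoured by 1,3-allylic strain and its geometry is carried into the triflate.

Step 3
Reactants: 5 (Z)-enol triflate (2.3 equiv); 6 3,5-dihydroxybenzaldehyde
Product: 7 3,5-bis{[(Z)-2-(3,5-dimethoxyphenyl)-1-(4-methoxyphenyl)ethenyl]oxy}benzaldehyde
Conditions: Pd2(dba)3 (5 mol%), t-BuXPhos (12 mol%), K3PO4, toluene, 100 °C
Reagents that add atoms: none
Why: Palladium-catalysed C–O cross-coupling of alkenyl triflates with phenols (Buchwald–Hartwig-type etherification) proceeds with retention of alkene geometry, and K3PO4 leaves the non-enolisable aldehyde alone.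

Step 4
Reactants: 7 bis(enol ether) aldehyde; 8 1-aminoindane of the enantiomeric series that gives 12
Product: 9 (E)-N-(indan-1-yl)imine of 7
Conditions: MgSO4, CH2Cl2, rt
Reagents that add atoms: none
Why: Condensation of an aromatic aldehyde with a primary amine gives the E aldimine, which installs the directing group and the stereocontrolling element in one move.

Step 5
Reactants: 9 (E)-N-(indan-1-yl)imine of 7
Product: 12 (2S,3R,5R,6S)-3,5-bis(3,5-dimethoxyphenyl)-2,6-bis(4-methoxyphenyl)-2,3,5,6-tetrahydrobenzo[1,2-b:5,4-b']difuran-4-carbaldehyde, via mono-cyclised imine 10 (not isolated), via bis-cyclised imine 11 (not isolated)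
Conditions: [RhCl(cyclooctene)2]2 (10 mol%), dicyclohexylphosphinoferrocene Fe(C5H5)(C5H4PCy2) (30 mol%), toluene, 90 °C; then 1 M aq. HCl, THF, rt
Reagents that add atoms: water, O
Why: The imine nitrogen holds monovalent rhodium next to the ring C–H lying between the imine-bearing carbon and an O-vinyl-bearing carbon; oxidative addition gives an aryl rhodium hydride, the hydride adds to the oxygen-bearing carbon of the tethered enol ether to give a six-membered rhodacycle with rhodium on the benzylic carbon, C–C reductive elimination forms the bond from the central ring to furan C3, and the imine then turns to the second ortho C–H and the same sequence closes the other arm. The closest known reaction type is the chelation-assisted (Murai-type) rhodium-catalysed intramolecular alkene hydroarylation of aromatic aldimines, established for an imine carrying a meta O-tethered β-aryl-β-aryloxyacrylate that closes to a 2-aryl-2,3-dihydrobenzofuran under control of an N-indanyl group; here it is run twice on an alkene that carries an aryl group in place of the ester. Each dihydrofuran ring closes through its aryl–C3 bond with the O–C2 bond already in place, by hydrometalation and reductive elimination from the six-membered metallacycle, so that both alkene carbons end up in the five-membered ring. C3 and C5 are set by the enol ether face that binds rhodium, which the indanyl group on the chelating nitrogen differentiates, while C2 and C6 follow from syn addition of aryl and H across the Z alkene, which places the two aryl groups of each ring cis; because the selection is made twice, the twofold-symmetric (3R,5R) product should be enriched beyond the selectivity of a single event, the mismatched pairing ending up in a separable diastereomer. The step needs site selectivity for the two positions ortho to the imine carbon over the position between the two oxygen atoms, which the chelate geometry secures, and hydride transfer to the oxygen-bearing alkene carbon, which is the only regiochemistry whose reductive elimination can give a ring (the alternative would need a four-membered ring and reverts). Aqueous acid then hydrolyses the imine and returns the auxiliary.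

Step 6
Reactants: 12 cis,cis-aldehyde
Product: 13 (2R,3R,5R,6R)-3,5-bis(3,5-dimethoxyphenyl)-2,6-bis(4-methoxyphenyl)-2,3,5,6-tetrahydrobenzo[1,2-b:5,4-b']difuran-4-carbaldehyde
Conditions: CF3CO2H, CH2Cl2, 0 °C → rt
Reagents that add atoms: none
Why: Reversible acid-induced heterolysis of each p-methoxybenzylic C2–O bond and reclosure by the phenol oxygen should equilibrate C2 and C6 to the more stable trans arrangement (epimerisation under thermodynamic control), while C3 and C5 carry no ionisable bond and intramolecular reclosure should outrun proton loss from the cation.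

Step 7
Reactants: 14 2,4-dimethoxybenzyl alcohol
Product: 15 (2,4-dimethoxybenzyl)triphenylphosphonium bromide
Conditions: PPh3·HBr, MeCN, 80 °C
Reagents that add atoms: triphenylphosphine hydrobromide, Br.c1ccc(cc1)P(c1ccccc1)c1ccccc1
Why: The electron-rich benzylic alcohol ionises under HBr and the benzylic cation is captured by triphenylphosphine (SN1-type phosphonium salt formation).

Step 8
Reactants: 13 trans,trans-aldehyde; 15 (2,4-dimethoxybenzyl)triphenylphosphonium bromide
Product: 17 (2R,3R,5R,6R)-4-[(E)-2-(2,4-dimethoxyphenyl)ethenyl]-3,5-bis(3,5-dimethoxyphenyl)-2,6-bis(4-methoxyphenyl)-2,3,5,6-tetrahydrobenzo[1,2-b:5,4-b']difuran, via phosphonium ylide 16 (not isolated)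
Conditions: KOtBu, THF, 0 °C; then 13, 0 → 40 °C
Reagents that add atoms: none
Why: Wittig olefination with a semi-stabilised ylide should tolerate the di-ortho-substituted aldehyde; the E isomer is drawn and any Z isomer is carried on, because both give the same cation in step 9.

Step 9
Reactants: 17 stilbene
Product: 18 octa-O-methyl ether of the target
Conditions: TsOH·H2O, CH2Cl2, 0 °C → rt
Reagents that add atoms: none
Why: Protonation of either stilbene isomer at the alkene carbon attached to the central ring gives the 2,4-dimethoxybenzylic cation, which is captured in a Friedel–Crafts ring closure by the ortho carbon of one of the two equivalent 3,5-dimethoxyphenyl groups (the known proton-induced closure of 4-styryl-2,3-diaryl-dihydrobenzofurans to dibenzocycloheptene-fused dihydrobenzofurans); the new centre should be set by the neighbouring furan stereocentres, because the aryl group is expected to stand pseudo-axial, away from the ortho methoxy group of the attacking ring and on the ring face that carries the adjacent furan C3–H, which is the (R) configuration of the target.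

Step 10
Reactants: 18 octa-O-methyl ether of the target
Product: 19 CNP0154047.1
Conditions: BBr3 (excess), CH2Cl2, −78 °C → rt; then MeOH, H2O
Reagents that add atoms: none
Why: Boron tribromide cleaves all eight aryl methyl ethers by the usual Lewis acid–bromide mechanism without touching the carbon skeleton, and since both dihydrofuran rings are already trans, any reversible opening of a benzylic C–O bond should return the same isomer.

**Compound list**

1 | 4'-methoxyacetophenone | CC(=O)c1ccc(OC)cc1 | starting material
2 | 1-bromo-3,5-dimethoxybenzene | COc1cc(Br)cc(OC)c1 | starting material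
3 | 2-(3,5-dimethoxyphenyl)-1-(4-methoxyphenyl)ethan-1-one | COc1ccc(cc1)C(=O)Cc1cc(OC)cc(OC)c1 | intermediate
4 | potassium (Z)-2-(3,5-dimethoxyphenyl)-1-(4-methoxyphenyl)ethenolate (not isolated) | COc1ccc(cc1)/C([O-])=C/c1cc(OC)cc(OC)c1.[K+] | intermediate
5 | (Z)-2-(3,5-dimethoxyphenyl)-1-(4-methoxyphenyl)ethenyl trifluoromethanesulfonate | COc1ccc(cc1)/C(OS(=O)(=O)C(F)(F)F)=C/c1cc(OC)cc(OC)c1 | intermediate
6 | 3,5-dihydroxybenzaldehyde | O=Cc1cc(O)cc(O)c1 | starting material
7 | 3,5-bis{[(Z)-2-(3,5-dimethoxyphenyl)-1-(4-methoxyphenyl)ethenyl]oxy}benzaldehyde | O=Cc1cc(O/C(=C\c2cc(OC)cc(OC)c2)c2ccc(OC)cc2)cc(O/C(=C\c2cc(OC)cc(OC)c2)c2ccc(OC)cc2)c1 | intermediate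
8 | 1-aminoindane (one enantiomer; indanyl stereocentre left unspecified in the SMILES, here and in all the imines) | NC1CCc2ccccc12 | starting material
9 | (E)-N-(indan-1-yl)-1-(3,5-bis{[(Z)-2-(3,5-dimethoxyphenyl)-1-(4-methoxyphenyl)ethenyl]oxy}phenyl)methanimine | c1(/C=N/C2CCc3ccccc23)cc(O/C(=C\c2cc(OC)cc(OC)c2)c2ccc(OC)cc2)cc(O/C(=C\c2cc(OC)cc(OC)c2)c2ccc(OC)cc2)c1 | intermediate
10 | (E)-N-(indan-1-yl)imine of (2S,3R)-3-(3,5-dimethoxyphenyl)-6-{[(Z)-2-(3,5-dimethoxyphenyl)-1-(4-methoxyphenyl)ethenyl]oxy}-2-(4-methoxyphenyl)-2,3-dihydro-1-benzofuran-4-carbaldehyde (not isolated) | COc1ccc([C@H]2Oc3cc(O/C(=C\c4cc(OC)cc(OC)c4)c4ccc(OC)cc4)cc(/C=N/C4CCc5ccccc45)c3[C@H]2c2cc(OC)cc(OC)c2)cc1 | intermediate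
11 | (E)-N-(indan-1-yl)imine of 12 (not isolated) | COc1ccc([C@H]2Oc3cc4c(c(/C=N/C5CCc6ccccc56)c3[C@H]2c2cc(OC)cc(OC)c2)[C@@H](c2cc(OC)cc(OC)c2)[C@@H](c2ccc(OC)cc2)O4)cc1 | intermediate
12 | (2S,3R,5R,6S)-3,5-bis(3,5-dimethoxyphenyl)-2,6-bis(4-methoxyphenyl)-2,3,5,6-tetrahydrobenzo[1,2-b:5,4-b']difuran-4-carbaldehyde (both rings 2,3-cis) | COc1ccc([C@H]2Oc3cc4c(c(C=O)c3[C@H]2c2cc(OC)cc(OC)c2)[C@@H](c2cc(OC)cc(OC)c2)[C@@H](c2ccc(OC)cc2)O4)cc1 | intermediate
13 | (2R,3R,5R,6R)-3,5-bis(3,5-dimethoxyphenyl)-2,6-bis(4-methoxyphenyl)-2,3,5,6-tetrahydrobenzo[1,2-b:5,4-b']difuran-4-carbaldehyde (both rings 2,3-trans) | COc1ccc([C@@H]2Oc3cc4c(c(C=O)c3[C@H]2c2cc(OC)cc(OC)c2)[C@@H](c2cc(OC)cc(OC)c2)[C@H](c2ccc(OC)cc2)O4)cc1 | intermediate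
14 | 2,4-dimethoxybenzyl alcohol | COc1ccc(CO)c(OC)c1 | starting material
15 | (2,4-dimethoxybenzyl)triphenylphosphonium bromide | COc1ccc(C[P+](c2ccccc2)(c2ccccc2)c2ccccc2)c(OC)c1.[Br-] | intermediate
16 | (2,4-dimethoxybenzylidene)triphenylphosphorane (not isolated) | COc1ccc(C=P(c2ccccc2)(c2ccccc2)c2ccccc2)c(OC)c1 | intermediate
17 | (2R,3R,5R,6R)-4-[(E)-2-(2,4-dimethoxyphenyl)ethenyl]-3,5-bis(3,5-dimethoxyphenyl)-2,6-bis(4-methoxyphenyl)-2,3,5,6-tetrahydrobenzo[1,2-b:5,4-b']difuran | COc1ccc([C@@H]2Oc3cc4c(c(/C=C/c5ccc(OC)cc5OC)c3[C@H]2c2cc(OC)cc(OC)c2)[C@@H](c2cc(OC)cc(OC)c2)[C@H](c2ccc(OC)cc2)O4)cc1 | intermediate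
18 | octa-O-methyl ether of the target (all five stereocentres as in the target) | COc1ccc([C@@H]2Oc3cc4c5c(c3[C@H]2c2cc(OC)cc(OC)c2)C[C@H](c2ccc(OC)cc2OC)c2c(OC)cc(OC)cc2[C@H]5[C@H](c2ccc(OC)cc2)O4)cc1 | intermediate
19 | CNP0154047.1 | Oc1ccc([C@@H]2Oc3cc4c5c(c3[C@H]2c2cc(O)cc(O)c2)C[C@H](c2ccc(O)cc2O)c2c(O)cc(O)cc2[C@H]5[C@H](c2ccc(O)cc2)O4)cc1 | target

**Step count and risks**

Total step count: 10. Longest linear sequence: 9 (steps 1–6 and 8–10; step 7 is a side branch).

Steps most likely to fail:

Step 5. The rhodium hydride may fail to insert the hindered 1,2-diaryl enol ether, the second arm may stay open, or facial selection may be poor. The fallback stays in the ester series for which this cyclisation is established and brings the aryl group in afterwards. Setting out from 6, twofold conjugate addition to methyl 3-(4-methoxyphenyl)propiolate (DABCO cat., MeCN) gives dimethyl (2Z,2'Z)-3,3'-[(5-formyl-1,3-phenylene)bis(oxy)]bis[3-(4-methoxyphenyl)prop-2-enoate] F1. Condensation with 1-aminoindane (enantiomer selected for the (2R,6R) configuration of F3, because here the oxygen-bearing C2 centre is the one that is kept) gives the imine F2. The rhodium conditions of step 5 close both rings to the cis,cis-diester imine F3. Aqueous HCl and then LiOH remove the auxiliary and the methyl esters to give the diacid F4; C3 and C5 equilibrate to trans under the base, which is of no consequence. A twofold decarboxylative arylation with 2 under nickel/photoredox dual catalysis (NiCl2(MeOCH2CH2OMe), 4,4'-di-tert-butyl-2,2'-bipyridine, Ir[dF(CF3)ppy]2(dtbbpy)PF6, Cs2CO3, DMF, blue light) then installs the two 3,5-dimethoxyphenyl groups, each benzylic C3 radical being captured anti to the neighbouring C2 aryl group, and the route is rejoined at 13.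

Step 6. The ring-opened benzylic cation may lose the neighbouring proton and re-protonate, which would erode C3/C5, or the equilibration may stall. The fallback makes the trans rings directly and has no cationic stage. Setting out from 7, triplet-sensitised contra-thermodynamic alkene isomerisation (Ir(ppy)3, blue light, MeCN) converts both arms into the E enol ether, in which the two aryl groups are cis, giving 3,5-bis{[(E)-2-(3,5-dimethoxyphenyl)-1-(4-methoxyphenyl)ethenyl]oxy}benzaldehyde F5. Condensation with 1-aminoindane (enantiomer chosen for the drawn configuration of 13) gives the imine F6. The rhodium cyclisation of step 5, now a syn addition across an E alkene, gives the trans,trans imine F7, and acid hydrolysis rejoins the route at 13.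

Step 10. The boron Lewis acid may open the benzylic furan C–O bonds with irreversible capture of the cation, or the eight-fold cleavage may stay incomplete. The fallback reverses the order of the last two events and uses a nucleophilic dealkylation. Setting out from 17, NaSEt in DMF at 130 °C cleaves all methyl ethers by attack at the methyl carbon to give the free octahydroxy stilbene F8, and dilute HCl in MeOH then closes the seven-membered ring on the free phenol, the setting in which this ring closure is best known, arriving at 19.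

Further compounds
F1 | step 5 | dimethyl (2Z,2'Z)-3,3'-[(5-formyl-1,3-phenylene)bis(oxy)]bis[3-(4-methoxyphenyl)prop-2-enoate] | O=Cc1cc(O/C(=C\C(=O)OC)c2ccc(OC)cc2)cc(O/C(=C\C(=O)OC)c2ccc(OC)cc2)c1
F2 | step 5 | (E)-N-(indan-1-yl)imine of F1 | c1(/C=N/C2CCc3ccccc23)cc(O/C(=C\C(=O)OC)c2ccc(OC)cc2)cc(O/C(=C\C(=O)OC)c2ccc(OC)cc2)c1
F3 | step 5 | dimethyl (2R,3S,5S,6R)-4-[(E)-(indan-1-ylimino)methyl]-2,6-bis(4-methoxyphenyl)-2,3,5,6-tetrahydrobenzo[1,2-b:5,4-b']difuran-3,5-dicarboxylate | COc1ccc([C@@H]2Oc3cc4c(c(/C=N/C5CCc6ccccc56)c3[C@@H]2C(=O)OC)[C@H](C(=O)OC)[C@H](c2ccc(OC)cc2)O4)cc1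
F4 | step 5 | (2R,3R,5R,6R)-4-formyl-2,6-bis(4-methoxyphenyl)-2,3,5,6-tetrahydrobenzo[1,2-b:5,4-b']difuran-3,5-dicarboxylic acid | COc1ccc([C@@H]2Oc3cc4c(c(C=O)c3[C@H]2C(O)=O)[C@@H](C(O)=O)[C@H](c2ccc(OC)cc2)O4)cc1
F5 | step 6 | 3,5-bis{[(E)-2-(3,5-dimethoxyphenyl)-1-(4-methoxyphenyl)ethenyl]oxy}benzaldehyde | O=Cc1cc(O/C(=C/c2cc(OC)cc(OC)c2)c2ccc(OC)cc2)cc(O/C(=C/c2cc(OC)cc(OC)c2)c2ccc(OC)cc2)c1
F6 | step 6 | (E)-N-(indan-1-yl)imine of F5 | c1(/C=N/C2CCc3ccccc23)cc(O/C(=C/c2cc(OC)cc(OC)c2)c2ccc(OC)cc2)cc(O/C(=C/c2cc(OC)cc(OC)c2)c2ccc(OC)cc2)c1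
F7 | step 6 | (E)-N-(indan-1-yl)imine of 13 | COc1ccc([C@@H]2Oc3cc4c(c(/C=N/C5CCc6ccccc56)c3[C@H]2c2cc(OC)cc(OC)c2)[C@@H](c2cc(OC)cc(OC)c2)[C@H](c2ccc(OC)cc2)O4)cc1
F8 | step 10 | (2R,3R,5R,6R)-4-[(E)-2-(2,4-dihydroxyphenyl)ethenyl]-3,5-bis(3,5-dihydroxyphenyl)-2,6-bis(4-hydroxyphenyl)-2,3,5,6-tetrahydrobenzo[1,2-b:5,4-b']difuran | Oc1ccc([C@@H]2Oc3cc4c(c(/C=C/c5ccc(O)cc5O)c3[C@H]2c2cc(O)cc(O)c2)[C@@H](c2cc(O)cc(O)c2)[C@H](c2ccc(O)cc2)O4)cc1
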